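**Plan**
- Retrosynthesis first cuts the C2–C3 bond of the quinone ring (C2 carries the methyl, C3 the phytyl chain). This opens the ring to an ortho-diacylbenzene held as its bis(silyl enol ether).
- The enabling feature: C2 and C3 are each the α-carbon of an aryl ketone (C1=O, C4=O), and both carbonyls sit ortho on the benzo ring. The quinone ring is therefore the doubly dehydrogenated form of a 1-propanoyl-2-acylbenzene, and α,α'-coupling of its two enol ethers is a six-membered closure.
- The next cuts are the aryl–C4 bond and the C1–ethyl bond (2-bromobenzaldehyde, ethyllithium and a C22 Weinreb amide joined in one flask), then C3–C1' (amide enolate plus phytyl bromide).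
- Forward: the chain is built first, attached to the benzene ring together with the propanoyl arm, oxidized to the diketone and silylated. The quinone ring is the only ring made and arises last, already at the quinone oxidation level.
- Stereochemistry: the 2'E alkene and the 7'R and 11'R centres come from natural phytol and are never touched. The sp3 centres formed on the way are transient.

Key step: step 6

Assumption: natural phytol is bought as the single (2E,7R,11R) isomer. The centres that are formed and erased again (carbinol carbon of 11, C2 and C3 of 14) are left undefined.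

**Step 1**
Reactants: 1 (2E,7R,11R)-phytol
Product: 2 (2E,7R,11R)-1-bromo-3,7,11,15-tetramethylhexadec-2-ene (phytyl bromide)
Conditions: PBr3 (0.4 equiv), pyridine (cat.), Et2O, −10 to 0 °C, dark; used without chromatography
Reagents that add atoms: phosphorus tribromide, BrP(Br)Br
Why: Bromide displaces the phosphite ester at the primary allylic carbon (standard SN2 conversion of an allylic alcohol into the bromide), and the low temperature should keep the attack at C1 so that the E alkene and the remote 7R and 11R centres stay as they are.

**Step 2**
Reactants: 3 N-methoxy-N-methylacetamide; 2 phytyl bromide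
Product: 5 (4E,9R,13R)-N-methoxy-N,5,9,13,17-pentamethyloctadec-4-enamide, via lithium amide enolate 4 (not isolated)
Conditions: 3 (1.5 equiv), LiN(iPr)2 (1.5 equiv), THF, −78 °C; then 2, DMPU, −78 → −40 °C; aq NH4Cl
Reagents that add atoms: none
Why: C-alkylation of a lithium amide enolate by a primary allylic bromide (SN2 at the unhindered CH2, not SN2' to a quaternary carbon) should join C3 to C1' without touching the alkene geometry; no stereocentre is formed.

**Step 3**
Reactants: 6 2-bromobenzaldehyde; 7 ethyllithium; 5 Weinreb amide from step 2
Product: 11 (4E,9R,13R)-1-[2-(1-hydroxypropyl)phenyl]-5,9,13,17-tetramethyloctadec-4-en-1-one, via lithium bromoaryl alkoxide 8 (not isolated), via dilithiated aryl alkoxide 9 (not isolated), via tetrahedral hemiaminal adduct 10 (not isolated)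
Conditions: 6 (1.3 equiv), EtLi (1.3 equiv), THF, −78 °C; tBuLi (2.6 equiv), −78 °C; 5 (1.0 equiv), −78 → 0 °C; aq NH4Cl
Reagents that add atoms: none
Why: Carbonyl addition of ethyllithium gives an alkoxide that protects the benzylic oxygen during bromine–lithium exchange, and the aryllithium should add only once to the amide because the chelated tetrahedral adduct survives until work-up (Weinreb ketone synthesis); the carbinol centre forms without control in both configurations and is removed in step 4.

**Step 4**
Reactants: 11 hydroxy ketone
Product: 12 (4E,9R,13R)-5,9,13,17-tetramethyl-1-(2-propanoylphenyl)octadec-4-en-1-one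
Conditions: nPr4NRuO4 (5 mol%), NMO (1.5 equiv), 4 Å MS, CH2Cl2, rt
Reagents that add atoms: none
Why: Ley–Griffith oxidation of the secondary benzylic alcohol should drain the open hydroxy ketone from its hemiketal equilibrium under neutral conditions that avoid dehydration to an isobenzofuran and spare the trisubstituted alkene; the carbinol stereocentre disappears.

**Step 5**
Reactants: 12 diketone
Product: 13 1-[(1Z)-1-(tert-butyldimethylsilyloxy)prop-1-en-1-yl]-2-[(1Z,4E,9R,13R)-1-(tert-butyldimethylsilyloxy)-5,9,13,17-tetramethyloctadeca-1,4-dien-1-yl]benzene
Conditions: TBSOTf (2.5 equiv), Et3N (5 equiv), CH2Cl2, −78 → 0 °C; filtration through Et3N-deactivated silica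
Reagents that add atoms: tert-butyldimethylsilyl trifluoromethanesulfonate, CC(C)(C)[Si](C)(C)OS(=O)(=O)C(F)(F)F
Why: Soft enolization (silyl triflate activation, amine deprotonation) should convert both aryl ketones into silyl enol ethers regiospecifically, since each has only one enolizable side; the Z geometry expected for aryl ketones is of no consequence because it is lost in step 6.

**Step 6**
Reactants: 13 bis(silyl enol ether)
Product: 16 phylloquinone, via dihydronaphthoquinone 14 (not isolated), via phylloquinol 15 (not isolated)
Conditions: (NH4)2Ce(NO3)6 (4.5 equiv), NaHCO3, MeCN–EtCN, high dilution, −30 → 0 °C, dark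
Reagents that add atoms: none
Why: Tetravalent cerium takes one electron from one of the two electron-rich aryl silyl enol ethers, and the resulting radical cation (an α-keto radical once silicon is lost) adds to the β-carbon of the neighbouring enol ether to form the C2–C3 bond; a second electron transfer and desilylation give diketone 14, whose C2–H and C3–H enolize to the naphthalene-1,4-diol 15, which two further equivalents of the oxidant convert into quinone 16. The closest known reaction types are the oxidative coupling of silyl enol ethers to 1,4-diketones by (NH4)2Ce(NO3)6, including intramolecular cases, and the routine oxidation of hydroquinones to quinones by the same reagent. The one ring that closes is the six-membered quinone ring, by 6-endo-trig attack of the α-carbon radical on the enol ether carbon that leaves an α-siloxy benzylic radical. No stereocentre has to be controlled: C2 and C3 of 14 form as a mixture and become sp2 on aromatization, and the 2'E alkene and the 7'R and 11'R centres take no part. The step needs chemoselectivity for the enol ethers over the isolated trisubstituted alkene, which their much lower oxidation potential should secure, and 6-endo closure over 5-exo closure and over intermolecular coupling, which the polarity match (electrophilic radical, nucleophilic β-carbon), the stabilised radical formed and the ortho placement of the two arms under dilution should secure. Low temperature should keep ring closure faster than the reversible three-membered closure of the homoallylic C3 radical, which could otherwise erode the E geometry.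

**Compound list**
1 | (2E,7R,11R)-phytol | OC/C=C(\C)CCC[C@H](C)CCC[C@H](C)CCCC(C)C | starting material
2 | (2E,7R,11R)-phytyl bromide | BrC/C=C(\C)CCC[C@H](C)CCC[C@H](C)CCCC(C)C | intermediate
3 | N-methoxy-N-methylacetamide | CC(=O)N(C)OC | starting material
4 | lithium enolate of N-methoxy-N-methylacetamide | C=C(O[Li])N(C)OC | intermediate
5 | (4E,9R,13R)-N-methoxy-N,5,9,13,17-pentamethyloctadec-4-enamide | CON(C)C(=O)CC/C=C(\C)CCC[C@H](C)CCC[C@H](C)CCCC(C)C | intermediate
6 | 2-bromobenzaldehyde | O=Cc1ccccc1Br | starting material
7 | ethyllithium | CC[Li] | starting material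
8 | lithium 1-(2-bromophenyl)propan-1-olate (both configurations) | CCC(O[Li])c1ccccc1Br | intermediate
9 | lithium 1-(2-lithiophenyl)propan-1-olate | CCC(O[Li])c1ccccc1[Li] | intermediate
10 | dilithium tetrahedral adduct of 9 and 5 | CCC(O[Li])c1ccccc1C(O[Li])(N(C)OC)CC/C=C(\C)CCC[C@H](C)CCC[C@H](C)CCCC(C)C | intermediate
11 | (4E,9R,13R)-1-[2-(1-hydroxypropyl)phenyl]-5,9,13,17-tetramethyloctadec-4-en-1-one (both configurations at the carbinol carbon; may equilibrate with its cyclic hemiketal) | CCC(O)c1ccccc1C(=O)CC/C=C(\C)CCC[C@H](C)CCC[C@H](C)CCCC(C)C | intermediate
12 | (4E,9R,13R)-5,9,13,17-tetramethyl-1-(2-propanoylphenyl)octadec-4-en-1-one | CCC(=O)c1ccccc1C(=O)CC/C=C(\C)CCC[C@H](C)CCC[C@H](C)CCCC(C)C | intermediate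
13 | bis(tert-butyldimethylsilyl enol ether) of 12, drawn as the expected Z,Z isomer | C/C=C(\O[Si](C)(C)C(C)(C)C)c1ccccc1/C(O[Si](C)(C)C(C)(C)C)=C/C/C=C(\C)CCC[C@H](C)CCC[C@H](C)CCCC(C)C | intermediate
14 | 2-methyl-3-[(2E,7R,11R)-3,7,11,15-tetramethylhexadec-2-en-1-yl]-2,3-dihydronaphthalene-1,4-dione (cis and trans at C2/C3) | CC1C(C/C=C(\C)CCC[C@H](C)CCC[C@H](C)CCCC(C)C)C(=O)c2ccccc2C1=O | intermediate
15 | 2-methyl-3-[(2E,7R,11R)-3,7,11,15-tetramethylhexadec-2-en-1-yl]naphthalene-1,4-diol (phylloquinol) | Cc1c(C/C=C(\C)CCC[C@H](C)CCC[C@H](C)CCCC(C)C)c(O)c2ccccc2c1O | intermediate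
16 | phylloquinone, 2-methyl-3-[(2E,7R,11R)-3,7,11,15-tetramethylhexadec-2-en-1-yl]naphthalene-1,4-dione | CC1=C(C/C=C(\C)CCC[C@H](C)CCC[C@H](C)CCCC(C)C)C(=O)c2ccccc2C1=O | target

**Count**
Total steps: 6. Longest linear sequence: 6 (1 → 2 → 5 → 11 → 12 → 13 → 16).

**Steps most likely to fail**

Step 6. The radical cation may lose silicon and return to the ketone before it closes, may couple between molecules, or may close in the 5-exo mode. The fallback replaces the one-electron coupling by a two-electron halogenation and alkylation and sets out from 13. NBS (1.0 equiv) in THF at −78 °C should brominate one enol ether and give 2-bromopropanoyl silyl enol ether F1 together with its regioisomer, the 2-bromoacyl silyl enol ether F2. Both converge: CsF in MeCN should unmask the remaining enol ether as an enolate that displaces the α-keto bromide in a 6-(enolendo)-exo-tet alkylation. This gives 14, where the fallback comes back to the route. Catalytic Et3N and air (or Ag2O) should then carry 14 through 15 to 16.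

Step 5. The first enol ether formed may add to the neighbouring silyl-activated ketone in a five-membered aldol closure faster than the second enolization takes place. The fallback drops the silyl enol ether and sets out from 12. Slow inverse addition of 12 to LiN(iPr)2 (2.5 equiv) in THF at −78 °C lets every molecule meet excess base and should give dilithium dienolate F3. Oxidation in the same flask with CuCl2 in DMF (enolate coupling by divalent copper) should give 14, where the fallback rejoins the route, and exposure to air then leads through 15 to 16.

Step 3. The aryllithium 9 may act as a base toward the α-CH2 of amide 5 instead of adding, which would return protonated arene and unchanged 5. The fallback changes the electrophile and the oxidation plan and sets out from 5. Reduction with iBu2AlH in THF at −78 °C should give the aldehyde (4E,9R,13R)-5,9,13,17-tetramethyloctadec-4-enal F4, which adds organolithiums much faster than it enolizes. Its addition to 9 should give the diol (4E,9R,13R)-1-[2-(1-hydroxypropyl)phenyl]-5,9,13,17-tetramethyloctadec-4-en-1-ol F5 as a diastereomer mixture. Double oxidation with nPr4NRuO4 and NMO should then give 12, where the fallback comes back to the route.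

**Further compounds**
F1 | step 6 | 2-bromo-1-{2-[(1Z,4E,9R,13R)-1-(tert-butyldimethylsilyloxy)-5,9,13,17-tetramethyloctadeca-1,4-dien-1-yl]phenyl}propan-1-one | CC(Br)C(=O)c1ccccc1/C(O[Si](C)(C)C(C)(C)C)=C/C/C=C(\C)CCC[C@H](C)CCC[C@H](C)CCCC(C)C
F2 | step 6 | (4E,9R,13R)-2-bromo-1-{2-[(1Z)-1-(tert-butyldimethylsilyloxy)prop-1-en-1-yl]phenyl}-5,9,13,17-tetramethyloctadec-4-en-1-one | C/C=C(\O[Si](C)(C)C(C)(C)C)c1ccccc1C(=O)C(Br)C/C=C(\C)CCC[C@H](C)CCC[C@H](C)CCCC(C)C
F3 | step 5 | dilithium dienolate of 12 | CC=C(O[Li])c1ccccc1C(O[Li])=CC/C=C(\C)CCC[C@H](C)CCC[C@H](C)CCCC(C)C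
F4 | step 3 | (4E,9R,13R)-5,9,13,17-tetramethyloctadec-4-enal | O=CCC/C=C(\C)CCC[C@H](C)CCC[C@H](C)CCCC(C)C
F5 | step 3 | (4E,9R,13R)-1-[2-(1-hydroxypropyl)phenyl]-5,9,13,17-tetramethyloctadec-4-en-1-ol | CCC(O)c1ccccc1C(O)CC/C=C(\C)CCC[C@H](C)CCC[C@H](C)CCCC(C)C
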